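**Plan**

- Retrosynthesis: the last operation removes three O-alkyl groups (the 3-O/2'-O methylene bridge, 4'-O-benzyl, 5-O-methyl). The C2–C1' bond between ring C and ring B is then cut inside the bridged compound, next the two acetal C–O bonds, and finally C3–O and the O1–C2/C2–C3 bonds of ring C.
- Forward, ring A and ring C: 3,4,5-trimethoxyphenol is O-methylated and acetylated with loss of the crowded ortho methyl; an enaminone cyclisation closes ring C, and C3 is hydroxylated through the 2,3-epoxide.
- Forward, ring B: O-benzylisovanillin is brominated, oxidised to the phenol (Dakin type) and attached to the C3 oxygen as an aryloxymethyl ether.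
- Enabling feature: the C3–OH of ring C and the C2'–OH of ring B lie on either side of the C2–C1' bond. One CH2 across these two oxygens holds C1'–Br over C2–H, so palladium can close a temporary seven-membered 1,3-dioxepine, which BCl3 opens again at the end.
- Stereochemistry: the target has no stereocentre; the two centres of the racemic cis epoxide in step 4 are erased in the same flask.
- The 5-oxygen is carried as the methyl ether already present in the acetophenone; chelation to C4=O lets BCl3 remove it selectively in the last step.

Key step: step 9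

Remark on the chemistry: AlCl3 is assumed to cleave the ortho methoxy group that is flanked by the acetyl group and a second methoxy group (the more crowded one), as is usual for 2,3,4,6-tetraalkoxyacetophenones. Direct acylation of the free phenol 1 would give the unwanted 5,6,7-oxygenation pattern, hence step 1.

**Route**

Step 1
Reactants: 1 3,4,5-trimethoxyphenol
Product: 2 1,2,3,5-tetramethoxybenzene
Conditions: MeI, K2CO3, acetone, reflux
Reagents that add atoms: iodomethane, CI
Why: Williamson O-methylation of the phenoxide gives the symmetrical tetramethyl ether, whose two free positions are equivalent and both lie between two methoxy groups.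

Step 2
Reactants: 2 1,2,3,5-tetramethoxybenzene
Product: 4 1-(2-hydroxy-3,4,6-trimethoxyphenyl)ethanone, via 2,3,4,6-tetramethoxyacetophenone 3 (not isolated)
Conditions: AcCl, AlCl3 (2.5 equiv), CH2Cl2, 0 °C → rt; then ice-water
Reagents that add atoms: acetyl chloride, CC(Cl)=O
Why: Friedel–Crafts acetylation takes place at the only free position type, and excess AlCl3 chelated to the new ketone then cleaves the more crowded ortho methyl ether, the classical entry to this hydroxyacetophenone.

Step 3
Reactants: 4 1-(2-hydroxy-3,4,6-trimethoxyphenyl)ethanone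
Product: 6 5,7,8-trimethoxy-4H-chromen-4-one, via enaminone 5 (not isolated)
Conditions: Me2NCH(OMe)2, toluene, 100 °C; concentrate; then conc. HCl, CH2Cl2, rt
Reagents that add atoms: N,N-dimethylformamide dimethyl acetal, COC(OC)N(C)C
Why: Condensation of the acetyl methyl group with the amide acetal gives the enaminone, and acid then induces conjugate addition of the phenol with loss of dimethylamine (enaminone route to 2,3-unsubstituted chromones).

Step 4
Reactants: 6 5,7,8-trimethoxy-4H-chromen-4-one
Product: 8 3-hydroxy-5,7,8-trimethoxy-4H-chromen-4-one, via cis-2,3-epoxychromanone 7 (not isolated)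
Conditions: DMDO, acetone/CH2Cl2, 0 °C → rt; evaporate; then TsOH·H2O (cat.), CH2Cl2, rt
Reagents that add atoms: dimethyldioxirane, CC1(C)OO1
Why: Dimethyldioxirane epoxidises the C2=C3 bond of chromones under neutral conditions, and acid opens the racemic cis epoxide at C2 (oxocarbenium ion stabilised by O1) with loss of H3 to give the 3-hydroxychromone, so that both transient stereocentres disappear.

Step 5
Reactants: 9 3-benzyloxy-4-methoxybenzaldehyde (O-benzylisovanillin)
Product: 10 5-benzyloxy-2-bromo-4-methoxybenzaldehyde
Conditions: Br2, NaOAc, AcOH, rt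
Reagents that add atoms: bromine, BrBr
Why: Electrophilic aromatic bromination goes para to the benzyloxy group and ortho to the formyl group, the established outcome for 3,4-dialkoxybenzaldehydes.

Step 6
Reactants: 10 5-benzyloxy-2-bromo-4-methoxybenzaldehyde
Product: 12 5-benzyloxy-2-bromo-4-methoxyphenol, via aryl formate 11 (not isolated)
Conditions: mCPBA, CH2Cl2, rt; then K2CO3 (cat.), MeOH, rt
Reagents that add atoms: 3-chloroperoxybenzoic acid, OOC(=O)c1cccc(Cl)c1
Why: In this Baeyer–Villiger (Dakin-type) oxidation the electron-rich aryl group, bearing a para methoxy group, migrates to oxygen, and mild methanolysis of the formate releases the phenol.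

Step 7
Reactants: 12 5-benzyloxy-2-bromo-4-methoxyphenol; 13 chloromethyl methyl sulfide
Product: 14 1-benzyloxy-4-bromo-2-methoxy-5-[(methylsulfanyl)methoxy]benzene
Conditions: NaH, NaI (cat.), DMF, 0 °C → rt
Reagents that add atoms: none
Why: Williamson alkylation of the sodium phenoxide with the iodide-activated α-chloro sulfide gives the methylthiomethyl ether, which carries the future acetal carbon.

Step 8
Reactants: 14 1-benzyloxy-4-bromo-2-methoxy-5-[(methylsulfanyl)methoxy]benzene; 8 3-hydroxy-5,7,8-trimethoxy-4H-chromen-4-one
Product: 16 3-[(5-benzyloxy-2-bromo-4-methoxyphenoxy)methoxy]-5,7,8-trimethoxy-4H-chromen-4-one, via aryl chloromethyl ether 15 (not isolated)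
Conditions: SO2Cl2, CH2Cl2, −78 → 0 °C, evaporate; then 8, K2CO3, DMF, 0 °C → rt
Reagents that add atoms: none
Why: SO2Cl2 turns the O,S-acetal into the aryl chloromethyl ether through a chlorosulfonium ion (Pummerer-type fragmentation with loss of MeSCl), and this α-chloro ether O-alkylates the enolic 3-OH, the only hydroxyl of 8, under carbonate.

Step 9
Reactants: 16 3-[(5-benzyloxy-2-bromo-4-methoxyphenoxy)methoxy]-5,7,8-trimethoxy-4H-chromen-4-one
Product: 17 3-O,2'-O-methylene acetal of 2-(4-benzyloxy-2-hydroxy-5-methoxyphenyl)-3-hydroxy-5,7,8-trimethoxy-4H-chromen-4-one (chromone-fused benzo-1,3-dioxepine)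
Conditions: Pd(OAc)2 (10 mol %), PCy3·HBF4 (20 mol %), PivOH (30 mol %), K2CO3 (2.5 equiv), anhydrous DMA, 110 °C, Ar
Reagents that add atoms: none
Why: Proposed new method: zerovalent palladium formed from Pd(OAc)2 and PCy3 inserts into C1'–Br, pivalate-assisted concerted metalation–deprotonation at divalent palladium then takes C2–H (the most acidic C–H of the chromone, next to O1 and vinylogous to C4=O), and reductive elimination from the eight-membered palladacycle forms C2–C1'. The closest known reaction type is the pivalate-assisted intramolecular direct arylation of aryl bromides across short oxygen tethers, together with palladium-catalysed C2–H arylation of chromones; new is their combination in a seven-membered closure onto a chromone. The single ring formed, the 1,3-dioxepine (C2, C3, O, CH2, O, C2', C1'), closes in a 7-endo sense with respect to C2=C3, both carbons of which end up in the new ring. No stereocentre is created. The step needs C2 regioselectivity and has to outrun hydrodebromination: the tether lets only C2–H reach the arylpalladium (the benzyl ether is para to bromine and the ring A C6–H is out of range), and the acidity of C2–H with the electron-rich phosphine favours metalation over reduction.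

Step 10
Reactants: 17 bridged 4'-O-benzyl-5-O-methyl flavonol
Product: 18 3,5-dihydroxy-2-(2,4-dihydroxy-5-methoxyphenyl)-7,8-dimethoxy-4H-chromen-4-one (target)
Conditions: BCl3 (excess), C6HMe5, CH2Cl2, −78 °C → rt; then H2O/THF
Reagents that add atoms: none
Why: Lewis-acid ether cleavage in which BCl3 chelated to C4=O breaks the adjacent 3-O–CH2 acetal bond and the peri 5-O–CH3 bond, and also removes the benzyl group (benzyl cation trapped by pentamethylbenzene); the non-chelated 7-, 8- and 5'-methyl ethers should remain, and aqueous work-up releases the acetal carbon as formaldehyde.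

**Compound list**

1 | 3,4,5-trimethoxyphenol | COc1cc(O)cc(OC)c1OC | starting material
2 | 1,2,3,5-tetramethoxybenzene | COc1cc(OC)c(OC)c(OC)c1 | intermediate
3 | 1-(2,3,4,6-tetramethoxyphenyl)ethanone (not isolated) | COc1cc(OC)c(C(C)=O)c(OC)c1OC | intermediate
4 | 1-(2-hydroxy-3,4,6-trimethoxyphenyl)ethanone | COc1cc(OC)c(C(C)=O)c(O)c1OC | intermediate
5 | (E)-3-(dimethylamino)-1-(2-hydroxy-3,4,6-trimethoxyphenyl)prop-2-en-1-one (not isolated) | COc1cc(OC)c(C(=O)/C=C/N(C)C)c(O)c1OC | intermediate
6 | 5,7,8-trimethoxy-4H-chromen-4-one | COc1cc(OC)c2c(=O)ccoc2c1OC | intermediate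
7 | cis-2,3-epoxy-5,7,8-trimethoxychroman-4-one, racemic, one enantiomer drawn (not isolated) | COc1cc(OC)c2C(=O)[C@@H]3O[C@@H]3Oc2c1OC | intermediate
8 | 3-hydroxy-5,7,8-trimethoxy-4H-chromen-4-one | COc1cc(OC)c2c(=O)c(O)coc2c1OC | intermediate
9 | 3-benzyloxy-4-methoxybenzaldehyde | COc1ccc(C=O)cc1OCc1ccccc1 | starting material
10 | 5-benzyloxy-2-bromo-4-methoxybenzaldehyde | COc1cc(Br)c(C=O)cc1OCc1ccccc1 | intermediate
11 | 5-benzyloxy-2-bromo-4-methoxyphenyl formate (not isolated) | COc1cc(Br)c(OC=O)cc1OCc1ccccc1 | intermediate
12 | 5-benzyloxy-2-bromo-4-methoxyphenol | COc1cc(Br)c(O)cc1OCc1ccccc1 | intermediate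
13 | chloromethyl methyl sulfide | CSCCl | starting material
14 | 1-benzyloxy-4-bromo-2-methoxy-5-[(methylsulfanyl)methoxy]benzene | COc1cc(Br)c(OCSC)cc1OCc1ccccc1 | intermediate
15 | 1-benzyloxy-4-bromo-5-(chloromethoxy)-2-methoxybenzene (not isolated) | COc1cc(Br)c(OCCl)cc1OCc1ccccc1 | intermediate
16 | 3-[(5-benzyloxy-2-bromo-4-methoxyphenoxy)methoxy]-5,7,8-trimethoxy-4H-chromen-4-one | COc1cc(OC)c2c(=O)c(OCOc3cc(OCc4ccccc4)c(OC)cc3Br)coc2c1OC | intermediate
17 | 3-O,2'-O-methylene acetal of 2-(4-benzyloxy-2-hydroxy-5-methoxyphenyl)-3-hydroxy-5,7,8-trimethoxy-4H-chromen-4-one | COc1cc2c(cc1OCc1ccccc1)OCOc1c-2oc2c(OC)c(OC)cc(OC)c2c1=O | intermediate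
18 | 3,5-dihydroxy-2-(2,4-dihydroxy-5-methoxyphenyl)-7,8-dimethoxy-4H-chromen-4-one | COc1cc(-c2oc3c(OC)c(OC)cc(O)c3c(=O)c2O)c(O)cc1O | target

**Count**

Total steps: 10. Longest linear sequence: 7 steps (steps 1, 2, 3, 4, 8, 9, 10, from 3,4,5-trimethoxyphenol); the ring B branch (steps 5–7) joins at step 8.

**Steps most likely to fail**

Step 9 (proposed new method). The arylpalladium intermediate may be reduced (hydrodebromination) before metalation, the seven-membered closure may be too slow, or the pyranone may be opened by base at 110 °C. The fallback gives up the tether and uses known C2 zincation of chromones followed by Negishi coupling. It sets out from 8 and 12. 8 is O-benzylated (BnBr, K2CO3, DMF) to 3-benzyloxy-5,7,8-trimethoxy-4H-chromen-4-one F1, and 12 is benzylated in the same way to 1,5-bis(benzyloxy)-2-bromo-4-methoxybenzene F2. F1 is zincated at C2 with TMPZnCl·LiCl (THF, rt) to (3-benzyloxy-5,7,8-trimethoxy-4-oxo-4H-chromen-2-yl)zinc chloride F3. F3 is coupled with F2 (Pd(OAc)2, SPhos, THF, 50 °C) to 3-benzyloxy-2-[2,4-bis(benzyloxy)-5-methoxyphenyl]-5,7,8-trimethoxy-4H-chromen-4-one F4. BCl3 with pentamethylbenzene, as in step 10, then removes the three benzyl groups and the 5-O-methyl group, and the route is rejoined at 18.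

Step 8. The electron-rich ring B may be chlorinated or sulfenylated by SO2Cl2 or the MeSCl it releases, and the chloromethyl ether may hydrolyse before it meets the chromone. The fallback builds the acetal carbon without electrophilic chlorine or sulfur. It sets out from 12, which is alkylated with bromomethyl acetate (Ag2O, MeCN, rt) to (5-benzyloxy-2-bromo-4-methoxyphenoxy)methyl acetate F5. TMSOTf-promoted exchange of the acetate for the 3-OH of 8 (CH2Cl2, molecular sieves, −40 °C) rejoins the route at 16.

Step 10. The benzyl cation may alkylate the resorcinol-type ring B despite the scavenger, and demethylation may stop short of, or go beyond, the 5-position. The fallback separates the cleavages by mechanism and sets out from 17. Hydrogenolysis (H2, Pd/C, EtOAc/MeOH) removes the benzyl group without any cation and gives the 3-O,2'-O-methylene acetal of 2-(2,4-dihydroxy-5-methoxyphenyl)-3-hydroxy-5,7,8-trimethoxy-4H-chromen-4-one F6. AlCl3 in MeCN at 60 °C, followed by warm dilute HCl, then cleaves only the two ethers chelated to C4=O (3-O–CH2 and 5-O–CH3) and rejoins the route at 18.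

**Further compounds**

F1 | step 9 | 3-benzyloxy-5,7,8-trimethoxy-4H-chromen-4-one | COc1cc(OC)c2c(=O)c(OCc3ccccc3)coc2c1OC
F2 | step 9 | 1,5-bis(benzyloxy)-2-bromo-4-methoxybenzene | COc1cc(Br)c(OCc2ccccc2)cc1OCc1ccccc1
F3 | step 9 | (3-benzyloxy-5,7,8-trimethoxy-4-oxo-4H-chromen-2-yl)zinc chloride | COc1cc(OC)c2c(=O)c(OCc3ccccc3)c([Zn]Cl)oc2c1OC
F4 | step 9 | 3-benzyloxy-2-[2,4-bis(benzyloxy)-5-methoxyphenyl]-5,7,8-trimethoxy-4H-chromen-4-one | COc1cc(-c2oc3c(OC)c(OC)cc(OC)c3c(=O)c2OCc2ccccc2)c(OCc2ccccc2)cc1OCc1ccccc1
F5 | step 8 | (5-benzyloxy-2-bromo-4-methoxyphenoxy)methyl acetate | COc1cc(Br)c(OCOC(C)=O)cc1OCc1ccccc1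
F6 | step 10 | 3-O,2'-O-methylene acetal of 2-(2,4-dihydroxy-5-methoxyphenyl)-3-hydroxy-5,7,8-trimethoxy-4H-chromen-4-one | COc1cc2c(cc1O)OCOc1c-2oc2c(OC)c(OC)cc(OC)c2c1=O
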